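**Plan**

- Numbering: ring C1(–chain)–C2H2–C3H=C4(–C14H2O)–C5H(OH)–C6H2; chain C7(=CH2)–C8H2–C9H=C10H–C11(OH)(C13H3)–C12H2O.
- Retrosynthesis: the two O–Si bonds are cut first, then C8–C9 (allylic chloride plus E-alkenylzirconocene), then C8–Cl and the C14–O acyl bond. Last, the π bonds C3=C4 and C7=CH2 are exchanged for the σ bond C3–C7 and a C4–O bond of a pinane spiro-oxirane.
- Enabling feature: ring atoms C3=C4(–C14H2–O)–C5(–O) with C7 attached at C1 are what a pinane leaves once its cyclobutane bond C3–C7 is cut. C7 was the CMe2 bridge (its methyls are now the =CH2 carbon and C8), C1 and C3 were the bridgeheads, and C14 was the exocyclic carbon on C4.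
- Forward order: the six-membered ring is never built; it is released from the bicyclo[3.1.1]heptane of (+)-α-pinene by opening the four-membered ring (step 5). C14 is then acylated, C8 chlorinated, the C9–C13 fragment joined at C8, and both silyl groups removed.
- Stereochemistry: C1 is the C5 bridgehead of (+)-α-pinene. C5 comes from hydride addition to pinocarvone anti to the dimethyl bridge. C11 comes from (R)-2-methylglycidol. The E C9=C10 bond comes from syn-hydrozirconation of a terminal alkyne.

Key step: step 5

Remark: (R)-2-methylglycidol is taken as a purchased compound (it is the Sharpless epoxidation product of 2-methylprop-2-en-1-ol); in the SMILES of zirconium compounds the η5-cyclopentadienyl rings are written as σ-bonded C5H5 groups.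

**Route**

Step 1
Reactants: 1 (+)-α-pinene
Product: 4 (1S,5S)-pinocarvone, via trans-pinocarveyl hydroperoxide 2 (not isolated), via trans-pinocarveyl peroxyacetate 3 (not isolated)
Conditions: O2, hν (visible), tetraphenylporphyrin (cat.), Ac2O, pyridine, DMAP (cat.), CH2Cl2, 20 °C
Reagents that add atoms: dioxygen, O=O
Why: Schenck ene reaction of singlet oxygen (oxygen adds at C3 anti to the dimethyl bridge, hydrogen leaves from the C2 methyl) gives the allylic hydroperoxide, whose peracetate undergoes Kornblum–DeLaMare-type elimination to the enone in the same pot; the transient C3 centre is erased and the bridgeheads are untouched.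

Step 2
Reactants: 4 (1S,5S)-pinocarvone
Product: 5 cis-pinocarveol, (1S,3S,5S)-6,6-dimethyl-2-methylidenebicyclo[3.1.1]heptan-3-ol
Conditions: NaBH4, CeCl3·7H2O, MeOH, −78 → 0 °C
Reagents that add atoms: none
Why: Luche 1,2-reduction of the enone; hydride should add to the carbonyl from the face anti to the dimethyl bridge because the bridge methyl covers the syn face, which places the hydroxyl syn to the bridge (3S).

Step 3
Reactants: 5 cis-pinocarveol
Product: 6 triisopropylsilyl ether of cis-pinocarveol
Conditions: TIPSOTf, 2,6-lutidine, CH2Cl2, −78 → 0 °C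
Reagents that add atoms: triisopropylsilyl trifluoromethanesulfonate, CC(C)[Si](C(C)C)(C(C)C)OS(=O)(=O)C(F)(F)F
Why: Silylation of a hindered secondary allylic alcohol with a silyl triflate and a hindered pyridine base; the bulky, weakly basic ether oxygen is chosen to screen its face in step 4 and to stay out of the cation chemistry of step 5.

Step 4
Reactants: 6 triisopropylsilyl ether of cis-pinocarveol
Product: 7 (1S,2R,3S,5S)-6,6-dimethyl-3-(triisopropylsilyloxy)spiro[bicyclo[3.1.1]heptane-2,2'-oxirane]
Conditions: dimethyldioxirane, acetone/CH2Cl2, −20 → 0 °C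
Reagents that add atoms: dimethyldioxirane, CC1(C)OO1
Why: Neutral epoxidation of the exocyclic 1,1-disubstituted alkene spares the acid-labile spiro-oxirane; approach anti to both the dimethyl bridge and the silyloxy group should set the spiro centre (2R) with the oxirane oxygen anti to the bridge, although either epimer would serve because this carbon becomes sp2 in step 5.

Step 5
Reactants: 7 spiro-oxirane
Product: 8 [(4S,6S)-4-(prop-1-en-2-yl)-6-(triisopropylsilyloxy)cyclohex-1-en-1-yl]methanol
Conditions: NH4NO3 (0.2 equiv), MeNO2, 40 °C
Reagents that add atoms: none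
Why: Hydrogen bonding from the ammonium ion polarises the tertiary C–O bond at the spiro carbon, and because the oxirane oxygen lies anti to the dimethyl bridge the cyclobutane bond from the adjacent bridgehead to the bridge carbon is antiperiplanar to it and should cleave in step with ionisation (Grob-type fragmentation), so that C3=C4 forms, the charge arrives on the tertiary C7 and loss of a methyl proton to nitrate or solvent gives C7=CH2 while the former oxirane CH2 becomes C14H2OH. The closest known reaction is the weak-acid isomerisation of β-pinene oxide (2,10-epoxypinane) to perillyl alcohol, the same oxirane-triggered opening of the pinane four-membered ring. No ring is closed: the four-membered ring opens and the bicycle becomes a monocyclic cyclohexene. No stereocentre is created, since pinane C5 becomes C1 and pinane C3 becomes C5 (target numbering) without any bond to them being touched, so the syn relation between silyloxy group and bridge is read out as the cis relation of 8. Fragmentation has to win over 1,2-hydride shift to an aldehyde, over proton loss without ring opening and over capture of the C7 cation by the neighbouring ether oxygen; the anti alignment and strain of the bridge bond, the inductive penalty that the adjacent C–O bond puts on an unassisted cation, the C–H bond next to the spiro carbon being syn to the leaving oxygen, and the bulk of the triisopropylsilyl group are expected to secure this.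

Step 6
Reactants: 8 allylic alcohol; 9 isobutyryl chloride
Product: 10 [(4S,6S)-4-(prop-1-en-2-yl)-6-(triisopropylsilyloxy)cyclohex-1-en-1-yl]methyl 2-methylpropanoate
Conditions: pyridine, DMAP (cat.), CH2Cl2, 0 °C
Reagents that add atoms: none
Why: Acylation of a primary allylic alcohol by an acid chloride under nucleophilic catalysis; the only other oxygen is silylated.

Step 7
Reactants: 10 isobutyrate
Product: 11 [(4S,6S)-4-(3-chloroprop-1-en-2-yl)-6-(triisopropylsilyloxy)cyclohex-1-en-1-yl]methyl 2-methylpropanoate
Conditions: Ca(OCl)2, CO2 (solid), CH2Cl2/H2O, 0 °C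
Reagents that add atoms: calcium hypochlorite, [Ca+2].[O-]Cl.[O-]Cl
Why: Ene-type allylic chlorination by hypochlorous acid made in situ: electrophilic chlorine adds to the terminal carbon of the 1,1-disubstituted alkene and a methyl proton is lost, giving the transposed 2-substituted allyl chloride; the ring alkene is deactivated by its two allylic C–O bonds and screened by the silyl group.

Step 8
Reactants: 12 (R)-2-methylglycidol
Product: 13 (2S)-2-methyloxirane-2-carbaldehyde
Conditions: Dess–Martin periodinane, CH2Cl2, 0 → 20 °C; filtered and used as a solution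
Reagents that add atoms: none
Why: Dess–Martin oxidation of a primary alcohol under non-aqueous, near-neutral conditions; the quaternary oxirane carbon has no α-hydrogen and cannot epimerise (the descriptor changes to S only through the priority rules).

Step 9
Reactants: 13 (2S)-2-methyloxirane-2-carbaldehyde
Product: 14 (2R)-2-ethynyl-2-methyloxirane
Conditions: dimethyl (1-diazo-2-oxopropyl)phosphonate, K2CO3, MeOH, 0 → 20 °C; volatile, carried on as an Et2O solution
Reagents that add atoms: dimethyl (1-diazo-2-oxopropyl)phosphonate, CC(=O)C(=[N+]=[N-])P(=O)(OC)OC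
Why: Seyferth–Gilbert homologation in the Ohira–Bestmann variant: the diazomethylphosphonate anion adds to the aldehyde, and elimination of phosphate, loss of N2 and 1,2-hydrogen shift of the alkylidene carbene give the terminal alkyne without touching the stereocentre.

Step 10
Reactants: 14 (2R)-2-ethynyl-2-methyloxirane; 15 isobutyric acid
Product: 16 (2R)-2-hydroxy-2-methylbut-3-yn-1-yl 2-methylpropanoate
Conditions: Cs2CO3 (0.1 equiv), DMF, 70 °C, sealed tube
Reagents that add atoms: none
Why: Carboxylate-catalysed SN2 opening of a 2,2-disubstituted oxirane by the carboxylic acid at the unsubstituted CH2; the C–O bond at the quaternary carbon is not broken, so the configuration is retained.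

Step 11
Reactants: 16 hydroxy ester
Product: 17 (2R)-2-methyl-2-(triethylsilyloxy)but-3-yn-1-yl 2-methylpropanoate
Conditions: TESOTf, 2,6-lutidine, CH2Cl2, −78 → 0 °C
Reagents that add atoms: triethylsilyl trifluoromethanesulfonate, CC[Si](CC)(CC)OS(=O)(=O)C(F)(F)F
Why: Silylation of the tertiary propargylic alcohol with a silyl triflate so that Cp2Zr(H)Cl in step 12 is not consumed by an O–H bond; the group is removed together with the ring silyl ether at the end.

Step 12
Reactants: 17 silylated alkyne; 11 allylic chloride
Product: 19 C5-O-triisopropylsilyl C11-O-triethylsilyl ether of the target, via E-alkenylzirconocene chloride 18 (not isolated)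
Conditions: 17, Cp2Zr(H)Cl (1.2 equiv), THF, 20 °C; then 11, CuCl (10 mol %), THF, 20 → 40 °C
Reagents that add atoms: none
Why: syn-Hydrozirconation of the terminal alkyne puts zirconium on the terminal carbon and fixes the E geometry; transmetalation to monovalent copper and allylic substitution on the allyl chloride (copper-catalysed allylation of alkenylzirconocenes) forms C8–C9, and because the allyl unit is symmetrical about C7 the SN2 and SN2′ modes give the same 1,4-diene.

Step 13
Reactants: 19 bis-silyl ether
Product: 20 target, [(4S,6S)-6-hydroxy-4-[(4E,6R)-6-hydroxy-6-methyl-7-(2-methylpropanoyloxy)hepta-1,4-dien-2-yl]cyclohex-1-en-1-yl]methyl 2-methylpropanoate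
Conditions: TBAF, AcOH (1:1), THF, 0 → 20 °C
Reagents that add atoms: none
Why: Fluoride cleavage of both silyl ethers, buffered with acetic acid so that the liberated C5 alkoxide cannot take over the neighbouring isobutyryl group (1,3-acyl shift) and the esters are not cleaved.

**Compound list**

1 | (+)-α-pinene, (1R,5R)-2,6,6-trimethylbicyclo[3.1.1]hept-2-ene | CC1=CC[C@@H]2C[C@H]1C2(C)C | starting material
2 | trans-pinocarveyl hydroperoxide, (1S,3R,5S)-3-hydroperoxy-6,6-dimethyl-2-methylidenebicyclo[3.1.1]heptane (OOH anti to the dimethyl bridge) | C=C1[C@H](OO)C[C@@H]2C[C@H]1C2(C)C | intermediate (not isolated)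
3 | trans-pinocarveyl peroxyacetate, (1S,3R,5S)-6,6-dimethyl-2-methylidenebicyclo[3.1.1]heptan-3-yl ethaneperoxoate | C=C1[C@H](OOC(C)=O)C[C@@H]2C[C@H]1C2(C)C | intermediate (not isolated)
4 | (1S,5S)-pinocarvone, (1S,5S)-6,6-dimethyl-2-methylidenebicyclo[3.1.1]heptan-3-one | C=C1C(=O)C[C@@H]2C[C@H]1C2(C)C | intermediate
5 | cis-pinocarveol, (1S,3S,5S)-6,6-dimethyl-2-methylidenebicyclo[3.1.1]heptan-3-ol (OH syn to the dimethyl bridge) | C=C1[C@@H](O)C[C@@H]2C[C@H]1C2(C)C | intermediate
6 | {[(1S,3S,5S)-6,6-dimethyl-2-methylidenebicyclo[3.1.1]heptan-3-yl]oxy}tri(propan-2-yl)silane | C=C1[C@@H](O[Si](C(C)C)(C(C)C)C(C)C)C[C@@H]2C[C@H]1C2(C)C | intermediate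
7 | (1S,2R,3S,5S)-6,6-dimethyl-3-(triisopropylsilyloxy)spiro[bicyclo[3.1.1]heptane-2,2'-oxirane] (oxirane O anti, silyloxy syn to the dimethyl bridge) | C1O[C@@]12[C@@H](O[Si](C(C)C)(C(C)C)C(C)C)C[C@@H]3C[C@H]2C3(C)C | intermediate
8 | [(4S,6S)-4-(prop-1-en-2-yl)-6-(triisopropylsilyloxy)cyclohex-1-en-1-yl]methanol | C=C(C)[C@H]1CC=C(CO)[C@@H](O[Si](C(C)C)(C(C)C)C(C)C)C1 | intermediate
9 | isobutyryl chloride, 2-methylpropanoyl chloride | CC(C)C(Cl)=O | starting material
10 | [(4S,6S)-4-(prop-1-en-2-yl)-6-(triisopropylsilyloxy)cyclohex-1-en-1-yl]methyl 2-methylpropanoate | C=C(C)[C@H]1CC=C(COC(=O)C(C)C)[C@@H](O[Si](C(C)C)(C(C)C)C(C)C)C1 | intermediate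
11 | [(4S,6S)-4-(3-chloroprop-1-en-2-yl)-6-(triisopropylsilyloxy)cyclohex-1-en-1-yl]methyl 2-methylpropanoate | C=C(CCl)[C@H]1CC=C(COC(=O)C(C)C)[C@@H](O[Si](C(C)C)(C(C)C)C(C)C)C1 | intermediate
12 | (R)-2-methylglycidol, [(2R)-2-methyloxiran-2-yl]methanol | C[C@@]1(CO)CO1 | starting material
13 | (2S)-2-methyloxirane-2-carbaldehyde | C[C@@]1(C=O)CO1 | intermediate
14 | (2R)-2-ethynyl-2-methyloxirane | C[C@@]1(C#C)CO1 | intermediate
15 | isobutyric acid, 2-methylpropanoic acid | CC(C)C(=O)O | starting material
16 | (2R)-2-hydroxy-2-methylbut-3-yn-1-yl 2-methylpropanoate | C#C[C@@](C)(O)COC(=O)C(C)C | intermediate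
17 | (2R)-2-methyl-2-(triethylsilyloxy)but-3-yn-1-yl 2-methylpropanoate | C#C[C@@](C)(O[Si](CC)(CC)CC)COC(=O)C(C)C | intermediate
18 | chlorobis(cyclopentadienyl)[(1E,3R)-3-methyl-4-(2-methylpropanoyloxy)-3-(triethylsilyloxy)but-1-en-1-yl]zirconium | Cl[Zr](/C=C/[C@@](C)(O[Si](CC)(CC)CC)COC(=O)C(C)C)(C1C=CC=C1)C1C=CC=C1 | intermediate (not isolated)
19 | [(4S,6S)-4-[(4E,6R)-6-methyl-7-(2-methylpropanoyloxy)-6-(triethylsilyloxy)hepta-1,4-dien-2-yl]-6-(triisopropylsilyloxy)cyclohex-1-en-1-yl]methyl 2-methylpropanoate | C=C(C/C=C/[C@@](C)(O[Si](CC)(CC)CC)COC(=O)C(C)C)[C@H]1CC=C(COC(=O)C(C)C)[C@@H](O[Si](C(C)C)(C(C)C)C(C)C)C1 | intermediate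
20 | CNP0599657.1, [(4S,6S)-6-hydroxy-4-[(4E,6R)-6-hydroxy-6-methyl-7-(2-methylpropanoyloxy)hepta-1,4-dien-2-yl]cyclohex-1-en-1-yl]methyl 2-methylpropanoate | C=C(C/C=C/[C@@](C)(O)COC(=O)C(C)C)[C@H]1CC=C(COC(=O)C(C)C)[C@@H](O)C1 | target

**Step count and risks**

Total step count: 13. Longest linear sequence: 9 steps (steps 1–7, 12 and 13, from (+)-α-pinene); the side-chain branch is 4 steps (steps 8–11).

Steps most likely to fail:

Step 5. The oxirane may ionise without help from the bridge bond, which would lead to hydride shift to an aldehyde or to proton loss with the bicycle intact. The C7 cation may also be captured by the silyl ether oxygen with loss of the silyl group. Ionisation next to the C–O bond may simply be slow. The fallback replaces heterolysis by homolysis and sets out from 7. Cp2TiCl (made from Cp2TiCl2 and Zn dust in THF at 20 °C; trivalent titanium) transfers one electron to the oxirane. The tertiary radical at the spiro carbon opens the cyclobutane by β-scission, as radicals on the pinane skeleton do. The resulting 2-propyl radical is trapped by a second Cp2TiCl, and β-hydride elimination leaves the prop-1-en-2-yl group. Protonolysis of the titanium alkoxide brings the route back at 8. No compound outside the compound list is formed (F0).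

Step 7. Hypochlorous acid may attack the ring alkene, the ring methine proton may be lost instead of a methyl proton, or the allyl chloride may be chlorinated again. The fallback sets out from 10 and installs the leaving group in two operations. Allylic hydroxylation with SeO2 (cat.) and t-BuOOH in CH2Cl2 at 20 °C should take place at the methyl group of the prop-1-en-2-yl unit, because the allylic positions at the more substituted end of the ring alkene already carry oxygen. This gives [(4S,6S)-4-(3-hydroxyprop-1-en-2-yl)-6-(triisopropylsilyloxy)cyclohex-1-en-1-yl]methyl 2-methylpropanoate F1. An Appel reaction (PPh3, CCl4, 40 °C) then converts the primary allylic alcohol into the chloride, and the route is rejoined at 11.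

Step 12. Cp2Zr(H)Cl may reduce the isobutyrate, the alkenylzirconocene may be protonated before it couples, or transmetalation and substitution at the branched allyl chloride may be sluggish. The fallback sets out from 16 (the free tertiary alcohol) and 11 and uses tin and palladium. Hydrostannation of 16 (Bu3SnH, PdCl2(PPh3)2 cat., THF, 0 °C) should place tin on the terminal carbon, away from the quaternary carbinol, giving (2R,3E)-2-hydroxy-2-methyl-4-(tributylstannyl)but-3-en-1-yl 2-methylpropanoate F2. Stille coupling of this stannane with 11 (Pd2(dba)3, AsPh3, NMP, 40 °C) relies on zerovalent palladium inserting into the allylic C–Cl bond well before the allylic ester, and gives [(4S,6S)-4-[(4E,6R)-6-hydroxy-6-methyl-7-(2-methylpropanoyloxy)hepta-1,4-dien-2-yl]-6-(triisopropylsilyloxy)cyclohex-1-en-1-yl]methyl 2-methylpropanoate F3. Removal of the single silyl group under the conditions of step 13 brings the route back at 20.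

Further compounds
F0 | step 5 | none | none
F1 | step 7 | [(4S,6S)-4-(3-hydroxyprop-1-en-2-yl)-6-(triisopropylsilyloxy)cyclohex-1-en-1-yl]methyl 2-methylpropanoate | C=C(CO)[C@H]1CC=C(COC(=O)C(C)C)[C@@H](O[Si](C(C)C)(C(C)C)C(C)C)C1
F2 | step 12 | (2R,3E)-2-hydroxy-2-methyl-4-(tributylstannyl)but-3-en-1-yl 2-methylpropanoate | CCCC[Sn](CCCC)(CCCC)/C=C/[C@@](C)(O)COC(=O)C(C)C
F3 | step 12 | [(4S,6S)-4-[(4E,6R)-6-hydroxy-6-methyl-7-(2-methylpropanoyloxy)hepta-1,4-dien-2-yl]-6-(triisopropylsilyloxy)cyclohex-1-en-1-yl]methyl 2-methylpropanoate | C=C(C/C=C/[C@@](C)(O)COC(=O)C(C)C)[C@H]1CC=C(COC(=O)C(C)C)[C@@H](O[Si](C(C)C)(C(C)C)C(C)C)C1
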